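**Plan**

- Retrosynthetic cuts, in order: first the bond between tetralin C4 and naphthalene C2', traced back through a [3,3] shift to a C2–O aryl ether with a C3=C4 alkene; then that C2–O bond together with the former bridgehead C4–O bond, traced to the opening of an oxygen-bridged bicycle by the naphthol oxygen; last the two bonds from the anisole ring to the bridgeheads, traced to 3-methoxybenzyne and furan.
- Enabling feature: naphthalene C2' (the carbon bonded to tetralin C4) is ortho to the naphthol oxygen on C1', and C4 is the far end of the allyl unit C2–C3–C4 whose C2 is next to carbinol C1. O–C1'=C2' and C2–C3=C4 are therefore the six atoms of an aromatic Claisen rearrangement.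
- Forward ring order: the tetralin carbocycle arises first as an oxabenzonorbornadiene ([4+2]); the oxygen bridge is then cut so that the furan oxygen stays as the C1 hydroxyl; the bought naphthalene is joined through O and relayed to C; the last alkene is saturated at the end.
- Stereochemistry: C1 and a temporary trans C2 centre come from a ligand-controlled rhodium-catalysed opening of the racemic oxabicycle, run as a kinetic resolution with the naphthol limiting. The suprafacial shift hands C2 on to C4 on the face opposite the C1 oxygen, giving the trans-1,4 pair (1S,4R).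

Key step: step 5

Numbering: tetralin atoms as in the target (C1 carbinol, C4 aryl-bearing, C5 methoxy-bearing); naphthalene atoms carry primes (C1' oxygen-bearing, C2' its ortho carbon, C8' methoxy-bearing). In the oxabicycle, C4 is the bridgehead peri to the methoxy group and C1 the remote one.

The enantiomer of the Josiphos ligand 1-[2-(diphenylphosphino)ferrocenyl]ethyldi-tert-butylphosphine that cleaves the C–O bond at the R-configured bridgehead and so gives the (1R,2R) series is used in step 3, with the sense checked by MTPA ester analysis before scale-up.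

**Route**

Step 1
Reactants: 1 3-bromoanisole; 2 furan (excess)
Product: 5 racemic 5-methoxy-1,4-epoxy-1,4-dihydronaphthalene, via 2-bromo-6-methoxyphenyllithium 3 (not isolated), via 3-methoxybenzyne 4 (not isolated)
Conditions: LiN(iPr)2, furan (excess), THF, −78 °C to rt
Reagents that add atoms: none
Why: The amide base should remove the proton between the methoxy and bromo groups (directed ortho-lithiation), aryllithium 3 should lose LiBr to give aryne 4, and the aryne should be trapped in situ by furan in a Diels–Alder [4+2] cycloaddition that builds the future tetralin carbocycle as an oxygen-bridged bicycle; the product is racemic and no control is sought here.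

Step 2
Reactants: 6 naphthalene-1,8-diol
Product: 7 8-methoxy-1-naphthol (8-methoxynaphthalen-1-ol)
Conditions: MeI (1 equiv), K2CO3 (1 equiv), acetone, reflux
Reagents that add atoms: iodomethane, CI
Why: Williamson ether synthesis that should stop at the monoether, because the first naphthoxide is stabilised by the peri O–H···O hydrogen bond and the hydroxyl left after methylation is hydrogen-bonded to the new methoxy group and is a weaker acid and nucleophile.

Step 3
Reactants: 5 racemic 5-methoxy-1,4-epoxy-1,4-dihydronaphthalene (about 2.2 equiv, of which the (1S,4R) enantiomer is the one consumed); 7 8-methoxy-1-naphthol (1 equiv, limiting)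
Product: 8 (1R,2R)-5-methoxy-2-[(8-methoxynaphthalen-1-yl)oxy]-1,2-dihydronaphthalen-1-ol
Conditions: [Rh(cod)Cl]2 (2.5 mol %), 1-[2-(diphenylphosphino)ferrocenyl]ethyldi-tert-butylphosphine (6 mol %; the Josiphos antipode that gives the (1R,2R) product), THF, 80 °C; chromatography
Reagents that add atoms: none
Why: Rhodium-catalysed asymmetric ring opening of an oxabenzonorbornadiene by a phenol-type nucleophile, run as a kinetic resolution: the chiral bisphosphine–rhodium complex should insert from the exo face into the bridgehead C–O bond it prefers, and the naphthol oxygen should attack the far allyl terminus anti to rhodium (SN2'), setting C1 and C2 trans; in the (1S,4R) enantiomer of 5 the ligand-preferred bond is the C4–O bond peri to the methoxy group, whose ionisation is also helped by the ortho methoxy group, so this matched enantiomer should be opened fast to 8 with the hydroxyl on the remote bridgehead, while the mismatched (1R,4S) enantiomer should be left unreacted once the limiting naphthol is used up and is removed by chromatography.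

Step 4
Reactants: 8 (1R,2R)-5-methoxy-2-[(8-methoxynaphthalen-1-yl)oxy]-1,2-dihydronaphthalen-1-ol
Product: 9 tert-butyl{[(1R,2R)-5-methoxy-2-[(8-methoxynaphthalen-1-yl)oxy]-1,2-dihydronaphthalen-1-yl]oxy}dimethylsilane
Conditions: TBSOTf, 2,6-lutidine, CH2Cl2, −78 °C
Reagents that add atoms: tert-butyldimethylsilyl trifluoromethanesulfonate, CC(C)(C)[Si](C)(C)OS(=O)(=O)C(F)(F)F
Why: O-silylation of a hindered secondary benzylic alcohol with a silyl triflate and a hindered pyridine base should be fast at low temperature and leaves the allylic aryl ether and both stereocentres untouched; the silyl ether removes the free hydroxyl whose protonation or dehydration would otherwise open a path to a naphthalene in the hot step that follows.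

Step 5
Reactants: 9 tert-butyl{[(1R,2R)-5-methoxy-2-[(8-methoxynaphthalen-1-yl)oxy]-1,2-dihydronaphthalen-1-yl]oxy}dimethylsilane
Product: 11 (1S,4R)-1-(tert-butyldimethylsilyloxy)-4-(1-hydroxy-8-methoxynaphthalen-2-yl)-5-methoxy-1,4-dihydronaphthalene, via dienone 10 (not isolated)
Conditions: PhNEt2 (degassed), 150 °C, Ar, base-washed sealed tube; used at once
Reagents that add atoms: none
Why: Proposed new method: heating should bring the ether oxygen, naphthalene C1' and C2' and dihydronaphthalene C2, C3 and C4 into a concerted [3,3] sigmatropic shift in which the C2–O bond breaks while the C4–C2' bond forms and the alkene moves from C3=C4 to C2=C3, giving 2H-naphthalen-1-one 10, which enolises at once to the naphthol. The closest known reactions are the thermal aromatic Claisen rearrangement of aryl cyclohex-2-enyl ethers (with 1,3-transfer of chirality), of cinnamyl aryl ethers and of allyl 1-naphthyl ethers (which deliver to C2), but the shift has not been shown on a 2-aryloxy-1,2-dihydronaphthalene. No ring is closed, since the six-membered array exists only in a folded, boat-like transition state imposed by the cyclic allyl unit. The new stereocentre C4 is controlled by the C2 stereocentre: the ring allows only suprafacial delivery of C2' to the face of C4 from which the oxygen departs at C2, which is the face opposite the C1 silyloxy group, so that the trans-1,2 pair becomes the trans-1,4 pair (4R) while C2 ceases to be a stereocentre. Site selectivity on the naphthalene is secured because the only other position ortho to the ether oxygen is the ring-fusion carbon, and the high double-bond character of C1'–C2' should make the shift fast. The step also needs the concerted shift to outrun heterolysis of the C2–O bond and loss of naphthol or silanol to an aromatic naphthalene, which the silyl ether at C1, the cis relation of H1 to the aryloxy group (no anti-periplanar elimination) and an acid-free, non-polar, weakly basic medium are expected to secure.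

Step 6
Reactants: 11 (1S,4R)-1-(tert-butyldimethylsilyloxy)-4-(1-hydroxy-8-methoxynaphthalen-2-yl)-5-methoxy-1,4-dihydronaphthalene
Product: 12 (1S,4R)-1-(tert-butyldimethylsilyloxy)-4-(1-hydroxy-8-methoxynaphthalen-2-yl)-5-methoxy-1,2,3,4-tetrahydronaphthalene
Conditions: 2-nitrobenzenesulfonohydrazide (excess), Et3N, CH2Cl2, rt
Reagents that add atoms: none
Why: Diimide, formed in situ by base-induced fragmentation of the sulfonyl hydrazide, should transfer two hydrogen atoms in a concerted syn fashion to the unpolarised cis-disubstituted C2=C3 alkene only, without metal hydride intermediates that could shift the alkene or cleave the benzylic C–O bond, so that C1 and C4, the arenes and the naphthol are left as they are.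

Step 7
Reactants: 12 (1S,4R)-1-(tert-butyldimethylsilyloxy)-4-(1-hydroxy-8-methoxynaphthalen-2-yl)-5-methoxy-1,2,3,4-tetrahydronaphthalene
Product: 13 (1S,4R)-4-(1-hydroxy-8-methoxynaphthalen-2-yl)-5-methoxy-1,2,3,4-tetrahydronaphthalen-1-ol
Conditions: Bu4NF, AcOH, THF, 0 °C to rt
Reagents that add atoms: none
Why: Fluoride-mediated desilylation cleaves the Si–O bond under conditions buffered by acetic acid, so that neither strong base acts on the naphthol and the benzylic C4–H nor acid ionises the benzylic C1–O bond, and the two stereocentres are not involved.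

**Compound list**

1 | 3-bromoanisole | COc1cccc(Br)c1 | starting material
2 | furan | c1ccoc1 | starting material
3 | 2-bromo-6-methoxyphenyllithium | [Li]c1c(Br)cccc1OC | intermediate
4 | 3-methoxybenzyne (1,2-didehydro-3-methoxybenzene) | COC1=CC=CC#C1 | intermediate
5 | racemic 5-methoxy-1,4-epoxy-1,4-dihydronaphthalene | COc1cccc2c1C1C=CC2O1 | intermediate
6 | naphthalene-1,8-diol | Oc1cccc2cccc(O)c12 | starting material
7 | 8-methoxy-1-naphthol | COc1cccc2cccc(O)c12 | intermediate
8 | (1R,2R)-5-methoxy-2-[(8-methoxynaphthalen-1-yl)oxy]-1,2-dihydronaphthalen-1-ol (trans) | COc1cccc2c1C=C[C@@H](Oc1cccc3cccc(OC)c13)[C@@H]2O | intermediate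
9 | tert-butyl{[(1R,2R)-5-methoxy-2-[(8-methoxynaphthalen-1-yl)oxy]-1,2-dihydronaphthalen-1-yl]oxy}dimethylsilane | COc1cccc2c1C=C[C@@H](Oc1cccc3cccc(OC)c13)[C@@H]2O[Si](C)(C)C(C)(C)C | intermediate
10 | (1S,4R)-1-(tert-butyldimethylsilyloxy)-5-methoxy-4-(8-methoxy-1-oxo-1,2-dihydronaphthalen-2-yl)-1,4-dihydronaphthalene (dienone; configuration at the transient C2' left open, the centre is lost on enolisation) | COc1cccc2c1[C@@H](C1C=Cc3cccc(OC)c3C1=O)C=C[C@@H]2O[Si](C)(C)C(C)(C)C | intermediate
11 | (1S,4R)-1-(tert-butyldimethylsilyloxy)-4-(1-hydroxy-8-methoxynaphthalen-2-yl)-5-methoxy-1,4-dihydronaphthalene (trans) | COc1cccc2c1[C@@H](c1ccc3cccc(OC)c3c1O)C=C[C@@H]2O[Si](C)(C)C(C)(C)C | intermediate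
12 | (1S,4R)-1-(tert-butyldimethylsilyloxy)-4-(1-hydroxy-8-methoxynaphthalen-2-yl)-5-methoxy-1,2,3,4-tetrahydronaphthalene | COc1cccc2c1[C@@H](c1ccc3cccc(OC)c3c1O)CC[C@@H]2O[Si](C)(C)C(C)(C)C | intermediate
13 | (1S,4R)-4-(1-hydroxy-8-methoxynaphthalen-2-yl)-5-methoxy-1,2,3,4-tetrahydronaphthalen-1-ol | COc1cccc2c1[C@@H](c1ccc3cccc(OC)c3c1O)CC[C@@H]2O | target

**Count**

Total steps: 7. Longest linear sequence: 6 steps (1, 3, 4, 5, 6, 7 from 3-bromoanisole); step 2 is a one-step branch.

**Steps most likely to fail**

Step 5 (bears the label). What may go wrong: heterolysis of the allylic C2–O bond, or loss of the naphthol or of silanol with aromatisation of the dihydronaphthalene, outruns the concerted shift; or the product alkene migrates into conjugation and erases C4. The fallback uses known chemistry only: the aryl–C4 bond is made by cross-coupling and C4 is set by hydroxyl-directed hydrogenation. It sets out from 7 and comes back to the route at 13.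

- Aryl partner: naphthol 7 is protected (MOMCl, iPr2NEt, CH2Cl2) as 1-methoxy-8-(methoxymethoxy)naphthalene F1. This is lithiated ortho to the acetal oxygen (n-BuLi, THF) and borylated (B(OiPr)3, then aqueous work-up) to [8-methoxy-1-(methoxymethoxy)naphthalen-2-yl]boronic acid F2.
- Tetralin partner: purchased 5-methoxy-3,4-dihydronaphthalen-1(2H)-one F3 is reduced by asymmetric transfer hydrogenation (RuCl[(S,S)-TsDPEN](p-cymene), HCO2H/Et3N) to (S)-5-methoxy-1,2,3,4-tetrahydronaphthalen-1-ol F4. Silylation (TBSCl, imidazole, DMF) gives tert-butyl{[(S)-5-methoxy-1,2,3,4-tetrahydronaphthalen-1-yl]oxy}dimethylsilane F5. Oxidation of the benzylic methylene next to the methoxy-bearing ring carbon (CrO3, 3,5-dimethylpyrazole, CH2Cl2) gives (S)-4-(tert-butyldimethylsilyloxy)-8-methoxy-3,4-dihydronaphthalen-1(2H)-one F6. Enolisation and triflation (KN(SiMe3)2, PhNTf2, THF, −78 °C) give (S)-4-(tert-butyldimethylsilyloxy)-8-methoxy-3,4-dihydronaphthalen-1-yl trifluoromethanesulfonate F7.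
- Union and end game: Suzuki–Miyaura coupling of F7 with F2 (Pd(OAc)2, SPhos, K3PO4, toluene/water) gives tert-butyl{[(S)-5-methoxy-4-[8-methoxy-1-(methoxymethoxy)naphthalen-2-yl]-1,2-dihydronaphthalen-1-yl]oxy}dimethylsilane F8. Desilylation (Bu4NF, THF) frees (S)-5-methoxy-4-[8-methoxy-1-(methoxymethoxy)naphthalen-2-yl]-1,2-dihydronaphthalen-1-ol F9. Hydrogenation with [Ir(cod)(PCy3)(py)]PF6 under H2 in CH2Cl2, in which the metal is held by the C1 hydroxyl and delivers hydrogen to C4 from the hydroxyl face, should place the aryl group trans and give (1S,4R)-5-methoxy-4-[8-methoxy-1-(methoxymethoxy)naphthalen-2-yl]-1,2,3,4-tetrahydronaphthalen-1-ol F10. Dilute HCl in aqueous THF at rt then removes the acetal to give 13.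

Step 3. What may go wrong: insufficient discrimination between the two bridgehead C–O bonds or between the two enantiomers of 5, so that the ether forms with low enantiomeric purity or mainly as the wrong constitutional isomer. The fallback takes the stereochemistry from a separation instead of from the catalyst; it sets out from 5 and 7 and comes back at 8. The opening is run with an achiral catalyst ([Rh(cod)Cl]2, 1,1'-bis(diphenylphosphino)ferrocene, THF, 80 °C) and a slight excess of 7, so that both enantiomers of 5 are consumed and the regiochemistry rests on the substrate bias alone. The racemic trans ether, which is 8 together with its mirror image (1S,2S)-5-methoxy-2-[(8-methoxynaphthalen-1-yl)oxy]-1,2-dihydronaphthalen-1-ol F11, is freed from any constitutional isomer on silica and resolved by preparative chromatography on a chiral stationary phase. Compound 8 then re-enters at step 4.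

Step 6. What may go wrong: base- or metal-induced migration of the C2=C3 alkene into conjugation (loss of the C4 centre), 1,4-elimination of silanol with aromatisation, or incomplete reduction of the hindered alkene. The fallback reverses the order of the last two operations and uses a homogeneous hydrogenation held by the free hydroxyl; it sets out from 11 and comes back at 13. Buffered fluoride (Bu4NF, AcOH, THF, 0 °C) removes the silyl group to give (1S,4R)-4-(1-hydroxy-8-methoxynaphthalen-2-yl)-5-methoxy-1,4-dihydronaphthalen-1-ol F12. This allylic alcohol is hydrogenated at once with [Ir(cod)(PCy3)(py)]PF6 under H2 (1 atm) in CH2Cl2, where binding of the cationic iridium to the C1 hydroxyl should make saturation of C2=C3 fast under neutral conditions, giving 13 directly.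

**Further compounds**

F1 | step 5 | 1-methoxy-8-(methoxymethoxy)naphthalene | COCOc1cccc2cccc(OC)c12
F2 | step 5 | [8-methoxy-1-(methoxymethoxy)naphthalen-2-yl]boronic acid | COCOc1c(B(O)O)ccc2cccc(OC)c12
F3 | step 5 | 5-methoxy-3,4-dihydronaphthalen-1(2H)-one (purchased) | COc1cccc2c1CCCC2=O
F4 | step 5 | (S)-5-methoxy-1,2,3,4-tetrahydronaphthalen-1-ol | COc1cccc2c1CCC[C@@H]2O
F5 | step 5 | tert-butyl{[(S)-5-methoxy-1,2,3,4-tetrahydronaphthalen-1-yl]oxy}dimethylsilane | COc1cccc2c1CCC[C@@H]2O[Si](C)(C)C(C)(C)C
F6 | step 5 | (S)-4-(tert-butyldimethylsilyloxy)-8-methoxy-3,4-dihydronaphthalen-1(2H)-one | COc1cccc2c1C(=O)CC[C@@H]2O[Si](C)(C)C(C)(C)C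
F7 | step 5 | (S)-4-(tert-butyldimethylsilyloxy)-8-methoxy-3,4-dihydronaphthalen-1-yl trifluoromethanesulfonate | COc1cccc2c1C(OS(=O)(=O)C(F)(F)F)=CC[C@@H]2O[Si](C)(C)C(C)(C)C
F8 | step 5 | tert-butyl{[(S)-5-methoxy-4-[8-methoxy-1-(methoxymethoxy)naphthalen-2-yl]-1,2-dihydronaphthalen-1-yl]oxy}dimethylsilane | COc1cccc2c1C(c1ccc3cccc(OC)c3c1OCOC)=CC[C@@H]2O[Si](C)(C)C(C)(C)C
F9 | step 5 | (S)-5-methoxy-4-[8-methoxy-1-(methoxymethoxy)naphthalen-2-yl]-1,2-dihydronaphthalen-1-ol | COc1cccc2c1C(c1ccc3cccc(OC)c3c1OCOC)=CC[C@@H]2O
F10 | step 5 | (1S,4R)-5-methoxy-4-[8-methoxy-1-(methoxymethoxy)naphthalen-2-yl]-1,2,3,4-tetrahydronaphthalen-1-ol | COc1cccc2c1[C@@H](c1ccc3cccc(OC)c3c1OCOC)CC[C@@H]2O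
F11 | step 3 | (1S,2S)-5-methoxy-2-[(8-methoxynaphthalen-1-yl)oxy]-1,2-dihydronaphthalen-1-ol | COc1cccc2c1C=C[C@H](Oc1cccc3cccc(OC)c13)[C@H]2O
F12 | step 6 | (1S,4R)-4-(1-hydroxy-8-methoxynaphthalen-2-yl)-5-methoxy-1,4-dihydronaphthalen-1-ol | COc1cccc2c1[C@@H](c1ccc3cccc(OC)c3c1O)C=C[C@@H]2O
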